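**Retrosynthetic overview**

1. Daphnodorin C ⇐ (H2, Pd/C) its pentabenzyl ether; the spiro benzofuranone ring and its two stereocentres (spiro carbon and the adjacent ArCH–O carbon) ⇐ NHC-catalysed syn hydroacylation across the furan C=C bond of a 3-(2-formylaryloxy)-2-arylbenzofuran.
2. That aryl ether ⇐ SNAr of a benzofuran-3-ol silyl ether on 2,4-bis(benzyloxy)-6-fluorobenzaldehyde; the benzofuran-3-ol ⇐ C3 iodination, lithiation and oxygenation of the flavan-fused 2-arylbenzofuran.
3. Pyran ring of the flavan ⇐ flavanone ⇐ one-flask aldol/SNAr (4+2) annulation of an aryl methyl ketone silyl enol ether with 4-(benzyloxy)benzaldehyde (C2–C3 and O1–C8a bonds, C2 stereocentre); the C4 carbonyl is then reduced away.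
4. The ketone ⇐ 1-(2,6-difluoro-4-hydroxyphenyl)ethanone by iodination, Sonogashira/benzofuran annulation and one regioselective SNAr with benzyl alcohol. Ring order: central benzene ring (purchased), furan ring, pyran ring, benzofuranone ring (its closure turns the furan into the dihydrofuran).
5. Enabling feature: in the pyran ring the O1–C2(H)(aryl) unit is a latent 4-hydroxybenzaldehyde C=O, C3 is the methyl carbon of an acetyl group once C4 is a ketone on C4a, and C8a is an oxygen-bearing carbon of the central ring ortho to C4a that can carry fluoride. The C4 ketone makes C3 an enolate carbon and C8a an SNAr site and is removed afterwards.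

Key step: step 5

Assumption: ketone 1 is taken as a purchasable building block, and for each chiral catalyst (steps 5 and 11) the enantiomeric series that delivers the configuration drawn is fixed in a first run.
Locants: flavan numbering (O1, C2, C3, C4, C4a, C8a) is used for the pyran ring. In the systematic names of the tricyclic intermediates (furo[2,3-h]chromene numbering) flavan C8a is C9b, and the furan carbons are C8 (aryl-bearing) and C9.

**Route**

Step 1
Reactants: 1 1-(2,6-difluoro-4-hydroxyphenyl)ethan-1-one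
Product: 2 1-(2,6-difluoro-4-hydroxy-3-iodophenyl)ethan-1-one
Conditions: NIS (1.0 equiv), CF3CO2H (cat.), MeCN, 0 °C to rt
Reagents that add atoms: N-iodosuccinimide, O=C1CCC(=O)N1I
Why: Electrophilic aromatic iodination of a phenol, in which the two positions ortho to the hydroxyl group are equivalent by symmetry, so only the degree of iodination has to be held by stoichiometry on this deactivated ring.

Step 2
Reactants: 2 1-(2,6-difluoro-4-hydroxy-3-iodophenyl)ethan-1-one; 3 1-(benzyloxy)-4-ethynylbenzene
Product: 5 1-{2-[4-(benzyloxy)phenyl]-4,6-difluoro-1-benzofuran-5-yl}ethan-1-one, via alkynylphenol 4 (not isolated)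
Conditions: PdCl2(PPh3)2 (3 mol%), CuI (5 mol%), Et3N, DMF, rt then 60 °C
Reagents that add atoms: none
Why: Sonogashira coupling of the electron-poor aryl iodide followed in the same flask by 5-endo-dig attack of the ortho phenoxide on the alkyne (the standard benzofuran annulation of ortho-iodophenols), which builds the furan ring and uses up the only phenol.

Step 3
Reactants: 5 1-{2-[4-(benzyloxy)phenyl]-4,6-difluoro-1-benzofuran-5-yl}ethan-1-one
Product: 6 1-{6-(benzyloxy)-2-[4-(benzyloxy)phenyl]-4-fluoro-1-benzofuran-5-yl}ethan-1-one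
Conditions: BnOH (1.05 equiv), NaH, THF/DMF, 0 °C to rt
Reagents that add atoms: benzyl alcohol, OCc1ccccc1
Why: Nucleophilic aromatic substitution of a fluoride ortho to the acetyl group; the two fluorides are electronically alike, but the one at benzofuran C6 has a C–H neighbour whereas the one at C4 is wedged between the acetyl group and the ring fusion, so the external alkoxide should take C6 and leave the C4 fluoride for the key step.

Step 4
Reactants: 6 1-{6-(benzyloxy)-2-[4-(benzyloxy)phenyl]-4-fluoro-1-benzofuran-5-yl}ethan-1-one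
Product: 7 [(1-{6-(benzyloxy)-2-[4-(benzyloxy)phenyl]-4-fluoro-1-benzofuran-5-yl}ethenyl)oxy]trimethylsilane
Conditions: Me3SiOTf, Et3N, CH2Cl2, 0 °C; used crude
Reagents that add atoms: trimethylsilyl trifluoromethanesulfonate, C[Si](C)(C)OS(=O)(=O)C(F)(F)F
Why: Soft enolisation and O-silylation of an aryl methyl ketone (silyl enol ether formation), the acetyl methyl group being the only enolisable position.

Step 5
Reactants: 7 [(1-{6-(benzyloxy)-2-[4-(benzyloxy)phenyl]-4-fluoro-1-benzofuran-5-yl}ethenyl)oxy]trimethylsilane; 8 4-(benzyloxy)benzaldehyde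
Product: 11 (2S)-5-(benzyloxy)-2,8-bis[4-(benzyloxy)phenyl]-2,3-dihydro-4H-furo[2,3-h]chromen-4-one, via ammonium enolate 9 (not isolated), via ammonium aldolate 10 (not isolated)
Conditions: 8 (1.2 equiv), O(9)-allyl-N-(9-anthracenylmethyl)cinchoninium or -cinchonidinium hydrogen difluoride (10 mol%; whichever pseudoenantiomer gives 2S), toluene/CH2Cl2, −50 to −20 °C, slow argon sweep
Reagents that add atoms: none
Why: Proposed new method: a fluoride-relay Mukaiyama aldol/SNAr (4+2) annulation in which the bifluoride desilylates 7 to the chiral ammonium enolate 9, 9 adds to aldehyde 8 (C2–C3 bond) to give aldolate 10, the alkoxide of 10 adds to the fluorine-bearing ring carbon C8a, which is the β-carbon of the aryl ketone, and fluoride leaves (O1–C8a bond), and the fluoride set free desilylates the next molecule of 7 or any O-silylated aldolate, so that a catalytic amount of the ammonium salt should suffice and Me3SiF is the only by-product. The closest known reactions are the chiral quaternary ammonium fluoride- or bifluoride-catalysed Mukaiyama aldol reaction, domino reactions in which an ammonium aryloxide catalyst is regenerated from the leaving group, and the base-mediated SNAr cyclisation of 2-fluoroaryl β-hydroxy ketones to chroman-4-ones. The pyranone ring closes in a 6-endo-trig addition (the ring contains the C8a=C4a bond that passes the charge on to the C4 carbonyl through an anionic σ-adduct) followed by loss of fluoride. The only new stereocentre, C2, is set by the catalyst: within the contact ion pair the chosen cinchona cation shields one face of the enolate and directs it to the Si face of 8 (2S), and since retro-aldol of 10 only returns 9 and 8 to the same chiral ion pair while the ring closure does not touch C2, the configuration is locked at the cyclisation. The step needs enantioface selectivity (catalyst, low temperature, no achiral fluoride source), regioselectivity (secured because step 3 left a single fluoride ortho to the acetyl group) and chemoselectivity over dehydration to the chalcone and base-induced ring opening of 11 (addressed by the cold, weakly basic, Lewis-acid-free medium and by the irreversible SNAr trap).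

Step 6
Reactants: 11 (2S)-5-(benzyloxy)-2,8-bis[4-(benzyloxy)phenyl]-2,3-dihydro-4H-furo[2,3-h]chromen-4-one
Product: 13 (2S)-5-(benzyloxy)-2,8-bis[4-(benzyloxy)phenyl]-3,4-dihydro-2H-furo[2,3-h]chromene, via flavan-4-ol 12 (not isolated)
Conditions: NaBH4, THF/MeOH, 0 °C; then Et3SiH (10 equiv), CF3CO2H added last, CH2Cl2, −20 °C
Reagents that add atoms: none
Why: Hydride reduction of the aryl ketone followed by ionic hydrogenation of the electron-rich benzylic alcohol (the C4 cation is stabilised by the ortho benzyloxy and para furan oxygens, and the excess silane should outrun intermolecular arylation) removes the activating carbonyl without touching C2.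

Step 7
Reactants: 13 (2S)-5-(benzyloxy)-2,8-bis[4-(benzyloxy)phenyl]-3,4-dihydro-2H-furo[2,3-h]chromene
Product: 14 (2S)-5-(benzyloxy)-2,8-bis[4-(benzyloxy)phenyl]-9-iodo-3,4-dihydro-2H-furo[2,3-h]chromene
Conditions: NIS (1.05 equiv), DMF, 0 °C, dark
Reagents that add atoms: N-iodosuccinimide, O=C1CCC(=O)N1I
Why: Electrophilic iodination at C3 of a 2-arylbenzofuran (C9 of the tricycle), the β-carbon of the cyclic enol ether and the most nucleophilic position of the molecule.

Step 8
Reactants: 14 (2S)-5-(benzyloxy)-2,8-bis[4-(benzyloxy)phenyl]-9-iodo-3,4-dihydro-2H-furo[2,3-h]chromene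
Product: 16 {[(2S)-5-(benzyloxy)-2,8-bis[4-(benzyloxy)phenyl]-3,4-dihydro-2H-furo[2,3-h]chromen-9-yl]oxy}trimethylsilane, via 9-lithio species 15 (not isolated)
Conditions: n-BuLi, THF, −100 °C; (Me3SiO)2, −100 to −40 °C; Me3SiCl; non-aqueous work-up, used crude
Reagents that add atoms: bis(trimethylsilyl) peroxide, C[Si](C)(C)OO[Si](C)(C)C
Why: Iodine–lithium exchange at very low temperature (to outrun ring opening of the 3-lithiobenzofuran) and electrophilic oxygenation of the aryllithium with the silyl peroxide give the silyl ether of the benzofuran-3-ol directly, and Me3SiCl turns the lithium silanolate co-product into inert hexamethyldisiloxane.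

Step 9
Reactants: 17 2,4,6-trifluorobenzaldehyde
Product: 19 2,4-bis(benzyloxy)-6-fluorobenzaldehyde, via monoether 18 (not isolated)
Conditions: BnOH (2.05 equiv), K2CO3, DMF, 0 to 40 °C
Reagents that add atoms: benzyl alcohol, OCc1ccccc1
Why: Twofold nucleophilic aromatic substitution on a formyl-activated trifluoroarene, the para fluoride (most activated, least hindered) reacting first, then one of the two equivalent ortho fluorides, while the third substitution is held back by the two donor groups now on the ring.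

Step 10
Reactants: 16 {[(2S)-5-(benzyloxy)-2,8-bis[4-(benzyloxy)phenyl]-3,4-dihydro-2H-furo[2,3-h]chromen-9-yl]oxy}trimethylsilane; 19 2,4-bis(benzyloxy)-6-fluorobenzaldehyde
Product: 20 2,4-bis(benzyloxy)-6-{[(2S)-5-(benzyloxy)-2,8-bis[4-(benzyloxy)phenyl]-3,4-dihydro-2H-furo[2,3-h]chromen-9-yl]oxy}benzaldehyde
Conditions: CsF (10 mol%), DMF, 60 °C, argon
Reagents that add atoms: none
Why: Fluoride-catalysed SNAr coupling of an aryl silyl ether with an activated aryl fluoride, driven by Si–F bond formation; the benzofuran-3-olate should attack through oxygen, which keeps the benzofuran aromatic, whereas C-arylation would have to build a congested quaternary carbon.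

Step 11
Reactants: 20 2,4-bis(benzyloxy)-6-{[(2S)-5-(benzyloxy)-2,8-bis[4-(benzyloxy)phenyl]-3,4-dihydro-2H-furo[2,3-h]chromen-9-yl]oxy}benzaldehyde
Product: 21 (2S,2'S,8'S)-4,5',6-tris(benzyloxy)-2',8'-bis[4-(benzyloxy)phenyl]-3',4'-dihydro-2'H,3H,8'H-spiro[1-benzofuran-2,9'-furo[2,3-h]chromen]-3-one
Conditions: cis-2-(2,6-dimethoxyphenyl)-4,5a,6,10b-tetrahydroindeno[2,1-b][1,2,4]triazolo[4,3-d][1,4]oxazin-2-ium tetrafluoroborate (15 mol%; the enantiomer that leads to 21), DBU (15 mol%), 1,4-dioxane, 80 °C, argon
Reagents that add atoms: none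
Why: Proposed new method: NHC-catalysed intramolecular dearomatising hydroacylation of the benzofuran C8=C9 bond, in which the carbene–aldehyde adduct (a hydroxy-enamine acyl-anion equivalent) bonds through carbon to C9 in a 5-exo-trig closure of the benzofuranone ring while its O–H proton passes to C8 in a concerted five-centre transition structure, so that acyl group and hydrogen arrive on the same face (the C8 aryl group ends cis to the benzofuranone oxygen, as in the target) and the chiral triazolylidene, by choosing the face of the planar benzofuran, sets the spiro carbon and C8 in the absolute sense independently of the remote flavan centre; the closest known reactions are the NHC-catalysed enantioselective hydroacylation of unactivated alkenes and of 3-tethered benzofurans to spirocyclic chromanones and the intramolecular Stetter reaction that gives 2,2-disubstituted benzofuran-3(2H)-ones.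

Step 12
Reactants: 21 (2S,2'S,8'S)-4,5',6-tris(benzyloxy)-2',8'-bis[4-(benzyloxy)phenyl]-3',4'-dihydro-2'H,3H,8'H-spiro[1-benzofuran-2,9'-furo[2,3-h]chromen]-3-one
Product: 22 daphnodorin C
Conditions: H2 (1 atm), Pd/C (10 wt%), EtOAc/MeOH, rt, stopped after five equivalents of H2
Reagents that add atoms: none
Why: Hydrogenolysis of the five benzyl ethers over palladium on carbon, under which the two ring-bound 2-aryl ethers and the hindered ketone are expected to survive, so no stereocentre is touched.

**Compound list**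

1 | 1-(2,6-difluoro-4-hydroxyphenyl)ethan-1-one | CC(=O)c1c(F)cc(O)cc1F | starting material
2 | 1-(2,6-difluoro-4-hydroxy-3-iodophenyl)ethan-1-one | CC(=O)c1c(F)cc(O)c(I)c1F | intermediate
3 | 1-(benzyloxy)-4-ethynylbenzene | C#Cc1ccc(OCc2ccccc2)cc1 | starting material
4 | 1-(3-{[4-(benzyloxy)phenyl]ethynyl}-2,6-difluoro-4-hydroxyphenyl)ethan-1-one | CC(=O)c1c(F)cc(O)c(C#Cc2ccc(OCc3ccccc3)cc2)c1F | intermediate (not isolated)
5 | 1-{2-[4-(benzyloxy)phenyl]-4,6-difluoro-1-benzofuran-5-yl}ethan-1-one | CC(=O)c1c(F)cc2oc(-c3ccc(OCc4ccccc4)cc3)cc2c1F | intermediate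
6 | 1-{6-(benzyloxy)-2-[4-(benzyloxy)phenyl]-4-fluoro-1-benzofuran-5-yl}ethan-1-one | CC(=O)c1c(OCc2ccccc2)cc2oc(-c3ccc(OCc4ccccc4)cc3)cc2c1F | intermediate
7 | [(1-{6-(benzyloxy)-2-[4-(benzyloxy)phenyl]-4-fluoro-1-benzofuran-5-yl}ethenyl)oxy]trimethylsilane | C=C(O[Si](C)(C)C)c1c(OCc2ccccc2)cc2oc(-c3ccc(OCc4ccccc4)cc3)cc2c1F | intermediate
8 | 4-(benzyloxy)benzaldehyde | O=Cc1ccc(OCc2ccccc2)cc1 | starting material
9 | enolate of ketone 6 as its chiral ammonium ion pair (anion drawn) | C=C([O-])c1c(OCc2ccccc2)cc2oc(-c3ccc(OCc4ccccc4)cc3)cc2c1F | intermediate (not isolated)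
10 | (3S)-3-[4-(benzyloxy)phenyl]-1-{6-(benzyloxy)-2-[4-(benzyloxy)phenyl]-4-fluoro-1-benzofuran-5-yl}-3-oxidopropan-1-one as its chiral ammonium ion pair (anion drawn) | [O-][C@H](c1ccc(OCc2ccccc2)cc1)CC(=O)c1c(OCc2ccccc2)cc2oc(-c3ccc(OCc4ccccc4)cc3)cc2c1F | intermediate (not isolated)
11 | (2S)-5-(benzyloxy)-2,8-bis[4-(benzyloxy)phenyl]-2,3-dihydro-4H-furo[2,3-h]chromen-4-one | O=C1C[C@@H](c2ccc(OCc3ccccc3)cc2)Oc2c1c(OCc1ccccc1)cc1oc(-c3ccc(OCc4ccccc4)cc3)cc21 | intermediate
12 | (2S)-5-(benzyloxy)-2,8-bis[4-(benzyloxy)phenyl]-3,4-dihydro-2H-furo[2,3-h]chromen-4-ol (both C4 epimers) | OC1C[C@@H](c2ccc(OCc3ccccc3)cc2)Oc2c1c(OCc1ccccc1)cc1oc(-c3ccc(OCc4ccccc4)cc3)cc21 | intermediate (not isolated)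
13 | (2S)-5-(benzyloxy)-2,8-bis[4-(benzyloxy)phenyl]-3,4-dihydro-2H-furo[2,3-h]chromene | C1C[C@@H](c2ccc(OCc3ccccc3)cc2)Oc2c1c(OCc1ccccc1)cc1oc(-c3ccc(OCc4ccccc4)cc3)cc21 | intermediate
14 | (2S)-5-(benzyloxy)-2,8-bis[4-(benzyloxy)phenyl]-9-iodo-3,4-dihydro-2H-furo[2,3-h]chromene | C1C[C@@H](c2ccc(OCc3ccccc3)cc2)Oc2c1c(OCc1ccccc1)cc1oc(-c3ccc(OCc4ccccc4)cc3)c(I)c21 | intermediate
15 | [(2S)-5-(benzyloxy)-2,8-bis[4-(benzyloxy)phenyl]-3,4-dihydro-2H-furo[2,3-h]chromen-9-yl]lithium | C1C[C@@H](c2ccc(OCc3ccccc3)cc2)Oc2c1c(OCc1ccccc1)cc1oc(-c3ccc(OCc4ccccc4)cc3)c([Li])c21 | intermediate (not isolated)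
16 | {[(2S)-5-(benzyloxy)-2,8-bis[4-(benzyloxy)phenyl]-3,4-dihydro-2H-furo[2,3-h]chromen-9-yl]oxy}trimethylsilane | C1C[C@@H](c2ccc(OCc3ccccc3)cc2)Oc2c1c(OCc1ccccc1)cc1oc(-c3ccc(OCc4ccccc4)cc3)c(O[Si](C)(C)C)c21 | intermediate
17 | 2,4,6-trifluorobenzaldehyde | O=Cc1c(F)cc(F)cc1F | starting material
18 | 4-(benzyloxy)-2,6-difluorobenzaldehyde | O=Cc1c(F)cc(OCc2ccccc2)cc1F | intermediate (not isolated)
19 | 2,4-bis(benzyloxy)-6-fluorobenzaldehyde | O=Cc1c(F)cc(OCc2ccccc2)cc1OCc1ccccc1 | intermediate
20 | 2,4-bis(benzyloxy)-6-{[(2S)-5-(benzyloxy)-2,8-bis[4-(benzyloxy)phenyl]-3,4-dihydro-2H-furo[2,3-h]chromen-9-yl]oxy}benzaldehyde | O=Cc1c(Oc2c(-c3ccc(OCc4ccccc4)cc3)oc3cc(OCc4ccccc4)c4c(c23)O[C@H](c2ccc(OCc3ccccc3)cc2)CC4)cc(OCc2ccccc2)cc1OCc1ccccc1 | intermediate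
21 | (2S,2'S,8'S)-4,5',6-tris(benzyloxy)-2',8'-bis[4-(benzyloxy)phenyl]-3',4'-dihydro-2'H,3H,8'H-spiro[1-benzofuran-2,9'-furo[2,3-h]chromen]-3-one (penta-O-benzyl daphnodorin C) | O=C1c2c(OCc3ccccc3)cc(OCc3ccccc3)cc2O[C@]12c1c(cc(OCc4ccccc4)c3c1O[C@H](c1ccc(OCc4ccccc4)cc1)CC3)O[C@H]2c1ccc(OCc2ccccc2)cc1 | intermediate
22 | daphnodorin C, (2S,2'S,8'S)-4,5',6-trihydroxy-2',8'-bis(4-hydroxyphenyl)-3',4'-dihydro-2'H,3H,8'H-spiro[1-benzofuran-2,9'-furo[2,3-h]chromen]-3-one | O=C1c2c(O)cc(O)cc2O[C@]12c1c(cc(O)c3c1O[C@H](c1ccc(O)cc1)CC3)O[C@H]2c1ccc(O)cc1 | target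

**Step count and risks**

Total step count: 12. Longest linear sequence: 11 steps (steps 1 to 8 and 10 to 12, from 1 to 22); step 9 is a one-step branch.

Steps most likely to fail:

1. Step 5 (Proposed new method). Process at risk: an uncatalysed fluoride-chain aldol pathway or reversible ring opening of the flavanone may erode the enantiomeric purity, and the relay may stall if O-silylated aldolate is only slowly reopened by fluoride. Fallback with known chemistry, setting out from 6 and coming back at 11: aldol condensation of ketone 6 with aldehyde 8 (pyrrolidine, EtOH, rt) should give the (E)-chalcone F1. Copper-catalysed asymmetric conjugate borylation (CuCl, NaOtBu, a Josiphos-type bisphosphine of the appropriate hand, B2pin2, MeOH, THF) should give the (S)-β-boryl ketone F2. Oxidation with NaBO3 (retention) should give the (S)-β-hydroxy ketone F3. Cs2CO3 in DMF (0 °C to rt) should then close the pyranone ring of 11 by SNAr. In this variant the C2 stereocentre comes from the borylation and not from an aldol addition.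

2. Step 11 (Proposed new method). Process at risk: the hindered, electron-rich 2,6-dioxygenated aldehyde may be slow to form the acyl-anion equivalent, and 6-endo closure onto C8 or loss of the aldehyde may compete with the 5-exo syn hydroacylation. Fallback with known chemistry, setting out from 14 and coming back at 21:
 - Iodine–lithium exchange on 14 as in step 8 and addition of the aryllithium to aldehyde 19 should give the diaryl carbinol F4 (mixture of carbinol epimers), and oxidation with Dess–Martin periodinane the 9-aroylbenzofuran F5.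
 - Conjugate reduction of this vinylogous ester with copper hydride (Cu(OAc)2, DTBM-SEGPHOS of the appropriate hand, polymethylhydrosiloxane, t-BuOH, toluene) and equilibration on work-up should give the trans-2,3-dihydrobenzofuran F6. The ArCH–O centre is set by the ligand or, failing that, by separating the two trans diastereomers that the remote flavan centre makes distinguishable.
 - Enolisation (KHMDS, THF, −78 °C) and chlorination with N-chlorosuccinimide on the enolate face anti to the neighbouring aryl group should give the tertiary α-chloro ketone F7.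
 - KOH in DMSO (SNAr hydroxylation of the fluoride ortho to the ketone) should generate the phenoxide, which displaces the tertiary chloride intramolecularly with inversion (the classical coumaranone closure). The ring oxygen thus ends cis to the aryl group, as in 21.

3. Step 10. Process at risk: C- instead of O-arylation of the ambident benzofuran-3-olate, or sluggish substitution on the donor-substituted fluoroaldehyde with competing addition to its formyl group. Fallback setting out from 14 and coming back at 20, with the polarity of the C–O bond formation reversed: Ullmann-type etherification of iodide 14 with the known phenol 2,4-bis(benzyloxy)-6-hydroxybenzaldehyde (CuI, picolinic acid, K3PO4, DMSO, 90 °C) should give 20 directly, bypassing 15 and 16. This fallback makes no new compound (F0).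

Further compounds
F1 | step 5 | (E)-3-[4-(benzyloxy)phenyl]-1-{6-(benzyloxy)-2-[4-(benzyloxy)phenyl]-4-fluoro-1-benzofuran-5-yl}prop-2-en-1-one | O=C(/C=C/c1ccc(OCc2ccccc2)cc1)c1c(OCc2ccccc2)cc2oc(-c3ccc(OCc4ccccc4)cc3)cc2c1F
F2 | step 5 | (3S)-3-[4-(benzyloxy)phenyl]-1-{6-(benzyloxy)-2-[4-(benzyloxy)phenyl]-4-fluoro-1-benzofuran-5-yl}-3-(4,4,5,5-tetramethyl-1,3,2-dioxaborolan-2-yl)propan-1-one | O=C(C[C@H](B1OC(C)(C)C(C)(C)O1)c1ccc(OCc2ccccc2)cc1)c1c(OCc2ccccc2)cc2oc(-c3ccc(OCc4ccccc4)cc3)cc2c1F
F3 | step 5 | (3S)-3-[4-(benzyloxy)phenyl]-1-{6-(benzyloxy)-2-[4-(benzyloxy)phenyl]-4-fluoro-1-benzofuran-5-yl}-3-hydroxypropan-1-one | O=C(C[C@H](O)c1ccc(OCc2ccccc2)cc1)c1c(OCc2ccccc2)cc2oc(-c3ccc(OCc4ccccc4)cc3)cc2c1F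
F4 | step 11 | [2,4-bis(benzyloxy)-6-fluorophenyl][(2S)-5-(benzyloxy)-2,8-bis[4-(benzyloxy)phenyl]-3,4-dihydro-2H-furo[2,3-h]chromen-9-yl]methanol (carbinol epimers) | C1C[C@@H](c2ccc(OCc3ccccc3)cc2)Oc2c1c(OCc1ccccc1)cc1oc(-c3ccc(OCc4ccccc4)cc3)c(C(O)c3c(F)cc(OCc4ccccc4)cc3OCc3ccccc3)c21
F5 | step 11 | [2,4-bis(benzyloxy)-6-fluorophenyl][(2S)-5-(benzyloxy)-2,8-bis[4-(benzyloxy)phenyl]-3,4-dihydro-2H-furo[2,3-h]chromen-9-yl]methanone | C1C[C@@H](c2ccc(OCc3ccccc3)cc2)Oc2c1c(OCc1ccccc1)cc1oc(-c3ccc(OCc4ccccc4)cc3)c(C(=O)c3c(F)cc(OCc4ccccc4)cc3OCc3ccccc3)c21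
F6 | step 11 | trans-8,9-dihydro derivative of F5 (aroyl group trans to the C8 aryl group; C2 and C8 configured as in 21) | O=C(c1c(F)cc(OCc2ccccc2)cc1OCc1ccccc1)[C@@H]1c2c(cc(OCc3ccccc3)c3c2O[C@H](c2ccc(OCc4ccccc4)cc2)CC3)O[C@H]1c1ccc(OCc2ccccc2)cc1
F7 | step 11 | 9-chloro derivative of F6 (chlorine trans to the C8 aryl group) | O=C(c1c(F)cc(OCc2ccccc2)cc1OCc1ccccc1)[C@@]1(Cl)c2c(cc(OCc3ccccc3)c3c2O[C@H](c2ccc(OCc4ccccc4)cc2)CC3)O[C@H]1c1ccc(OCc2ccccc2)cc1
F0 | step 10 | none | none
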